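**Remark on numbering.** Unit 1 is the chromanone with the 4‑hydroxyphenyl group, unit 2 the one with the 4‑methoxyphenyl group. In each unit ring A is the benzo ring and ring C the pyranone ring. Compound numbers are those of the steps and the compound list.

## Analysis of the target

Target 26 is a biflavanone: two chroman‑4‑one units joined by a single C–C bond from C3 of unit 1 to C8 of unit 2. It has three stereocentres. C2 (R) and C3 (S) of unit 1 carry trans, diequatorial aryl groups; C2 (S) of unit 2 is remote and cannot be relayed from the other two. C3 of unit 1 is an acidic α‑keto methine that equilibrates to the trans isomer. Both flavanone rings can open to chalcones by retro‑oxa‑Michael reaction under base or strong acid, which would erase the C2 centres. Five free phenols on two phloroglucinol rings make the molecule prone to oxidation, and the one methyl ether must survive whatever frees the other oxygens. The hard part is the C3–C8 bond, which joins an sp3 carbon flanked by a ketone and a stereocentre to an aromatic carbon lying between two oxygens. In addition, the three oxygens of ring A of unit 2 must be told apart so that unit 2 closes as the 8‑linked and not the 6‑linked flavanone. The strategy rests on that ring: it is a phloroglucinol with C8 between the oxygens at C7 and C8a, which is the pattern a vinylketene/ynol ether benzannulation delivers, so the ring can be grown around the C3–C8 bond instead of being coupled to it.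

## Retrosynthetic reasoning

**26 ⇐ 25 ⇐ 24 (protecting groups).** All oxygens that end as OH are masked by groups that fall to fluoride or to a chelating boron Lewis acid. These are the benzyl ethers on unit 1, the silyl ether at C7 of unit 2, and the ethyl ether at C5 of unit 2, which sits peri to the C4 carbonyl. The methyl ether of the 4‑methoxyphenyl group is unchelated and not benzylic, so it stays. Deprotection comes last because the free polyphenol is the least robust compound of the route.

**24 ⇐ 22 + 23 (C2–aryl bond of unit 2).** Cutting this bond leads back to chromone 22 and boronic acid 23. The forward reaction is an enantioselective conjugate arylation under catalyst control, which is the right kind of control for a stereocentre far from the others. It runs without base, which unit 1 needs. The methoxyphenyl group enters with its ether already in place.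

**22 ⇐ 20 ⇐ 19 (ring C of unit 2).** The pyranone is cut at O1–C2 and C2–C3 to the ortho‑hydroxyacetophenone 20. The acetyl group is cut from the ring carbon ortho to the phenol, leading to aryl acetate 19 by a Fries transform. The forward rearrangement must put the acyl group between the ester oxygen and the ethoxy group. The only other free position is para to the ester oxygen and shielded by the silyl ether. Because C5 oxygen is already an ethyl ether, the pyranone can only close through the oxygen next to C8, which fixes the 8‑linkage.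

**19 ⇐ 18 ⇐ 16 ⇐ 15 (C4 carbonyl and C3 of unit 1).** The ketone is traced to the C3=C4 double bond of chromene 16 by hydroboration and oxidation of the organoborane. Borane adds anti to the C2 aryl group and gives the 2,3‑cis ketone 18. C3 is then set by equilibration to the trans isomer 19, so only C2 needs absolute control. The phenol of 15 is acetylated first: the acetate protects it from borane and oxidant and is the Fries precursor, so no separate protecting step is spent.

**15 ⇐ 9 + 10 (ring A of unit 2).** This is the key disconnection. The benzene ring is cut at C8–C8a and C6–C7 into siloxyalkyne 9 and cyclobutenone 10. What is gained is that the crowded C3–C8 bond exists beforehand as an ordinary alkenyl–alkynyl bond. In addition, the three oxygens emerge already differentiated as free OH, silyl ether and ethyl ether. The forward reaction must give the regiochemistry with OH and OSi on either side of the chromenyl carbon, and it must not racemise C2 of the chromene.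

**9 ⇐ 6 ⇐ 5 (the ynol ether).** The siloxyalkyne comes from terminal alkyne 6 by oxidation of its acetylide and O‑silylation. Alkyne 6 comes from aldehyde 5 by one‑carbon homologation. Both are mild, low‑temperature operations that leave C2 alone.

**5 ⇐ 2 + 4; 2 ⇐ 1; 4 ⇐ 3 (ring C of unit 1).** The chromene aldehyde is cut at O1–C2 and C3–C4 into salicylaldehyde 2 and cinnamaldehyde 4. The forward domino oxa‑Michael/aldol condensation under iminium catalysis sets C2, the one stereocentre of unit 1 that must be made under absolute control. It does so on unhindered partners and is driven by an irreversible dehydration. Compounds 2 and 4 come in one step each from commercial 1 and 3.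

## Alternatives that were turned down

**Alternative 1: aryne insertion to the α‑aryl chalcone.** Unit 1 is cut at O1–C8a and C4–C4a. In the forward step the fluoride‑generated 3,5‑bis(benzyloxy)benzyne A3 inserts into the acyl–oxygen bond of the (E)‑2,3‑diarylacrylic acid A2 and gives the 2'‑hydroxy‑α‑aryl chalcone A1.
- For: it is convergent and makes the ketone and the phenol in one operation. The crowded C3–C8 bond is already present in A2 as a plain aryl–carbon bond, so on that point it is as strong as the chosen route. Its protecting‑group pattern (two equal acetal ethers, one para benzyl ether) also settles the 6/8 question, and more simply.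
- Against: the key step closes no ring and sets no stereocentre. C2 and C3 must then both come from an enantioselective 6‑endo oxa‑Michael closure of a twisted, trisubstituted enone carrying a di‑ortho‑substituted aryl group. That closure is reversible and has no close precedent on such a substrate. Aryl ester formation by O–H insertion competes, and the aryne precursor costs several steps.
- Comparison: it reaches the skeleton sooner, but the whole stereochemical burden falls on one unproven cyclisation. The chosen route instead fixes C2 first, in an irreversible domino step on simple partners.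

**Alternative 2: deoxybenzoin–aldehyde annulation.** Unit 1 is cut at C2–C3 and O1–C2. The 2'‑hydroxydeoxybenzoin A5 condenses with aldehyde 3, and the resulting α‑aryl chalcone cyclises under a bifunctional primary amine–thiourea catalyst to the trans‑2,3‑diaryl chromanone A4.
- For: it is the shortest route, clearly better in step count. Ring C and both stereocentres of unit 1 arise in one pot, and trans follows from thermodynamics.
- Against: condensation at a methylene flanked by a di‑ortho‑substituted aryl group is slow. The enantio‑determining oxa‑Michael step is reversible under the same amine that catalyses it. The product has an acidic C3–H, so the configuration at C2 can leak away through ring opening.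
- Comparison: the chosen route pays several more steps, but C2 is never again subject to a reversible ring closure.

**Alternative 3: enamine/quinone methide annulation at the flavan level.** Unit 1 is cut at C3–C4 and O1–C2 at a lower oxidation state. The enamine of arylacetaldehyde A7 adds to the ortho‑quinone methide released from sulfone A8, and lactolisation gives chroman‑2‑ol A6 with C3 defined.
- For: enamine additions to quinone methides are reliable, and C3 is set by the catalyst.
- Against: the centre it controls (C3) is the one that later becomes epimerisable next to the ketone, so the control has little lasting value. C2 still needs an aryl group installed at the lactol. C4 must be oxidised from CH2 to C=O late, in a molecule full of benzylic ethers and electron‑rich rings. The hindered α‑aryl aldehyde A7 forms its enamine slowly.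
- Comparison: the chosen route brings in the C4 oxygen by hydroboration of an alkene that the domino step leaves behind, and so avoids a late C–H oxidation.

Key step: step 6

Remark: the sense of induction of the two chiral catalysts (steps 3 and 12) is assigned from the usual shielding models; should either deliver the antipode, its enantiomer is used with nothing else changed.

## Route

Step 1
Reactants: 1 2,4,6-trihydroxybenzaldehyde
Product: 2 2,4-bis(benzyloxy)-6-hydroxybenzaldehyde
Conditions: BnBr (2.05 equiv), K2CO3 (2.1 equiv), DMF, 0 °C → rt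
Reagents that add atoms: benzyl bromide, BrCc1ccccc1
Why: Williamson etherification; the para hydroxyl and one ortho hydroxyl are alkylated, while the last ortho hydroxyl is held in the hydrogen bond to the formyl group and is left when the bromide is limited to two equivalents.

Step 2
Reactants: 3 4-(benzyloxy)benzaldehyde
Product: 4 (E)-3-[4-(benzyloxy)phenyl]prop-2-enal
Conditions: Ph3P=CHCHO (1.0 equiv), toluene, 80 °C
Reagents that add atoms: (triphenylphosphoranylidene)acetaldehyde, O=CC=P(c1ccccc1)(c1ccccc1)c1ccccc1
Why: Wittig olefination with a stabilised ylide, which should give the E enal; the aromatic aldehyde reacts faster than the product enal, so a second homologation is kept small.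

Step 3
Reactants: 2 2,4-bis(benzyloxy)-6-hydroxybenzaldehyde; 4 (E)-3-[4-(benzyloxy)phenyl]prop-2-enal
Product: 5 (2S)-5,7-bis(benzyloxy)-2-[4-(benzyloxy)phenyl]-2H-chromene-3-carbaldehyde
Conditions: (R)-2-[diphenyl(trimethylsilyloxy)methyl]pyrrolidine (20 mol%), 2-nitrobenzoic acid (20 mol%), 4 Å molecular sieves, toluene, rt, dark
Reagents that add atoms: none
Why: Domino oxa-Michael/aldol condensation under iminium–enamine catalysis; the phenol of 2 adds to the β-carbon of the E-iminium ion of 4 on the face away from the diphenyl(silyloxy)methyl group, which sets C2, and the enamine then closes onto the formyl group and dehydrates irreversibly, which pulls the reversible oxa-Michael step forward.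

Step 4
Reactants: 5 (2S)-5,7-bis(benzyloxy)-2-[4-(benzyloxy)phenyl]-2H-chromene-3-carbaldehyde
Product: 6 (2S)-5,7-bis(benzyloxy)-2-[4-(benzyloxy)phenyl]-3-ethynyl-2H-chromene
Conditions: MeC(O)C(N2)P(O)(OMe)2 (1.5 equiv), K2CO3 (2 equiv), MeOH/THF, 0 °C → rt
Reagents that add atoms: dimethyl (1-diazo-2-oxopropyl)phosphonate, CC(=O)C(=[N+]=[N-])P(=O)(OC)OC
Why: Seyferth–Gilbert homologation in its Ohira–Bestmann form; carbonate in methanol is too weak to touch C2–H, which is not vinylogous to the aldehyde, and conjugate addition of methanol at C4 is disfavoured because that carbon carries the electron-rich ring A.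

Step 5
Reactants: 6 (2S)-5,7-bis(benzyloxy)-2-[4-(benzyloxy)phenyl]-3-ethynyl-2H-chromene
Product: 9 (2S)-5,7-bis(benzyloxy)-2-[4-(benzyloxy)phenyl]-3-[(triisopropylsilyloxy)ethynyl]-2H-chromene, via lithium acetylide 7 (not isolated), via lithium ynolate 8 (not isolated)
Conditions: LiN(SiMe3)2, THF, −78 °C; t-BuOOLi (from t-BuOOH and LiN(SiMe3)2), −78 → 0 °C; i-Pr3SiOSO2CF3, −78 → 0 °C
Reagents that add atoms: tert-butyl hydroperoxide, CC(C)(C)OO; triisopropylsilyl trifluoromethanesulfonate, CC(C)[Si](OS(=O)(=O)C(F)(F)F)(C(C)C)C(C)C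
Why: Electrophilic oxygen transfer from lithium tert-butyl peroxide to the acetylide carbon gives the ynolate, and the bulky silyl triflate traps it on oxygen as the siloxyalkyne; the amide base removes only the alkyne proton, not C2–H.

Step 6
Reactants: 9 (2S)-5,7-bis(benzyloxy)-2-[4-(benzyloxy)phenyl]-3-[(triisopropylsilyloxy)ethynyl]-2H-chromene; 10 3-ethoxycyclobut-2-en-1-one
Product: 15 2-[(2S)-5,7-bis(benzyloxy)-2-(4-benzyloxyphenyl)-2H-chromen-3-yl]-5-ethoxy-3-(triisopropylsilyloxy)phenol, via ethoxyvinylketene 11 (not isolated), via vinylcyclobutenone 12 (not isolated), via dienylketene 13 (not isolated), via cyclohexadienone 14 (not isolated)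
Conditions: 10 (1.5 equiv, slow addition), degassed toluene, 80 °C, dark
Reagents that add atoms: none
Why: Danheiser benzannulation, a reagent-free cascade of four pericyclic steps. Heating opens 10 by 4π-electrocyclic reaction to ethoxyvinylketene 11; siloxyalkyne 9, nucleophilic at the carbon that carries the chromenyl group, adds to the ketene C=O carbon in a regiospecific [2+2] cycloaddition to give vinylcyclobutenone 12. 12 reopens (4π) to dienylketene 13, which closes by thermal disrotatory 6π-electrocyclisation (forming C4a–C8a), the one ring closure that stays in the product and the origin of ring A of unit 2, and dienone 14 tautomerises to 15; the net new skeletal bonds are C8–C8a and C6–C7. The closest known reaction type is the benzannulation of cyclobutenones with triisopropylsiloxyalkynes to resorcinol monosilyl ethers. No stereocentre is formed (the sp3 carbon of 12 is lost on ring opening) and C2 of the chromene is a spectator. Three selectivities are needed: regiochemistry of the [2+2] step, secured by the polarisation of the ynol ether, which places OH and OSi on either side of the chromenyl carbon and OEt para to it; chemoselectivity for the alkyne over the chromene alkene, secured because ketenes add far faster to ynol ethers than to styrenes; and retention of C2, secured by the absence of acid, base and light and by working at the lowest temperature at which 10 opens, below that of reversible oxa-6π opening of the 2H-chromene. The congested C3–C8 bond is never made by coupling, since it is the unhindered alkenyl–alkynyl bond of 9.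

Step 7
Reactants: 15 2-[(2S)-5,7-bis(benzyloxy)-2-(4-benzyloxyphenyl)-2H-chromen-3-yl]-5-ethoxy-3-(triisopropylsilyloxy)phenol
Product: 16 2-[(2S)-5,7-bis(benzyloxy)-2-(4-benzyloxyphenyl)-2H-chromen-3-yl]-5-ethoxy-3-(triisopropylsilyloxy)phenyl acetate
Conditions: Ac2O, Et3N, 4-(dimethylamino)pyridine (cat.), CH2Cl2, 0 °C → rt
Reagents that add atoms: acetic anhydride, CC(=O)OC(C)=O
Why: Acylation of the phenol under base only, which the acid-sensitive chromene tolerates; the acetate shields the phenol from borane and oxidant in step 8 and is the precursor of the Fries rearrangement in step 10.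

Step 8
Reactants: 16 2-[(2S)-5,7-bis(benzyloxy)-2-(4-benzyloxyphenyl)-2H-chromen-3-yl]-5-ethoxy-3-(triisopropylsilyloxy)phenyl acetate
Product: 18 2-[(2R,3R)-5,7-bis(benzyloxy)-2-(4-benzyloxyphenyl)-4-oxochroman-3-yl]-5-ethoxy-3-(triisopropylsilyloxy)phenyl acetate (2,3-cis), via alkylborane 17 (not isolated)
Conditions: BH3·THF, THF, 0 °C → rt; then N-methylmorpholine N-oxide (excess), (n-Pr4N)RuO4 (5 mol%), 4 Å molecular sieves, CH2Cl2, rt
Reagents that add atoms: N-methylmorpholine N-oxide, C[N+]1([O-])CCOCC1
Why: Hydroboration places boron on the less substituted C4 and hydrogen on C3, syn and on the face away from the pseudoaxial C2 aryl group, which gives the 2,3-cis arrangement; the amine N-oxide converts C–B into C–O–B and perruthenate oxidises this to the ketone in the same pot (known one-pot conversion of alkenes into ketones through the organoborane), without aqueous base, so the aryl acetate is kept and the acid-labile benzylic alcohol is never isolated.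

Step 9
Reactants: 18 2-[(2R,3R)-5,7-bis(benzyloxy)-2-(4-benzyloxyphenyl)-4-oxochroman-3-yl]-5-ethoxy-3-(triisopropylsilyloxy)phenyl acetate
Product: 19 2-[(2R,3S)-5,7-bis(benzyloxy)-2-(4-benzyloxyphenyl)-4-oxochroman-3-yl]-5-ethoxy-3-(triisopropylsilyloxy)phenyl acetate (2,3-trans)
Conditions: Et3N (0.5 equiv), CH2Cl2, 0 °C → rt, monitored
Reagents that add atoms: none
Why: Epimerisation of the acidic α-aryl ketone methine through its enolate to the thermodynamic trans isomer with both aryl groups equatorial, which sets C3; a weak amine and a short reaction time keep reprotonation far ahead of retro-oxa-Michael ring opening, which would erase C2.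

Step 10
Reactants: 19 2-[(2R,3S)-5,7-bis(benzyloxy)-2-(4-benzyloxyphenyl)-4-oxochroman-3-yl]-5-ethoxy-3-(triisopropylsilyloxy)phenyl acetate
Product: 20 (2R,3S)-3-[3-acetyl-4-ethoxy-2-hydroxy-6-(triisopropylsilyloxy)phenyl]-5,7-bis(benzyloxy)-2-(4-benzyloxyphenyl)chroman-4-one
Conditions: Sc(OSO2CF3)3 (20 mol%), toluene/MeNO2, 60 °C
Reagents that add atoms: none
Why: Fries rearrangement; the acyl group moves to the ring carbon ortho to the ester oxygen and next to OEt, where the product is held as a chelate, while the only other free carbon is para to the ester oxygen and shielded by the silyl ether. A catalytic triflate is chosen over stoichiometric TiCl4 or BCl3, which would cleave the peri benzyl ether of unit 1.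

Step 11
Reactants: 20 (2R,3S)-3-[3-acetyl-4-ethoxy-2-hydroxy-6-(triisopropylsilyloxy)phenyl]-5,7-bis(benzyloxy)-2-(4-benzyloxyphenyl)chroman-4-one
Product: 22 8-[(2R,3S)-5,7-bis(benzyloxy)-2-(4-benzyloxyphenyl)-4-oxochroman-3-yl]-5-ethoxy-7-(triisopropylsilyloxy)-4H-chromen-4-one, via enaminone 21 (not isolated)
Conditions: Me2NCH(OMe)2 (3 equiv), toluene, 80 °C; then 2 M HCl, CH2Cl2, rt
Reagents that add atoms: N,N-dimethylformamide dimethyl acetal, COC(OC)N(C)C
Why: Condensation of the methyl ketone with the amide acetal gives the enaminone, and acid then drives addition of the phenol oxygen and loss of dimethylamine to close the chromone; the methine of unit 1 has only one hydrogen and cannot condense, and because C5 is an ethyl ether the ring can only close through the oxygen next to C8.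

Step 12
Reactants: 22 8-[(2R,3S)-5,7-bis(benzyloxy)-2-(4-benzyloxyphenyl)-4-oxochroman-3-yl]-5-ethoxy-7-(triisopropylsilyloxy)-4H-chromen-4-one; 23 (4-methoxyphenyl)boronic acid
Product: 24 (2S)-8-[(2R,3S)-5,7-bis(benzyloxy)-2-(4-benzyloxyphenyl)-4-oxochroman-3-yl]-5-ethoxy-2-(4-methoxyphenyl)-7-(triisopropylsilyloxy)chroman-4-one
Conditions: 23 (3 equiv), Pd(OCOCF3)2 (10 mol%), (R)-4-tert-butyl-2-(pyridin-2-yl)-4,5-dihydrooxazole (12 mol%), NH4PF6 (30 mol%), H2O (5 equiv), ClCH2CH2Cl, 60 °C
Reagents that add atoms: none
Why: Palladium-catalysed asymmetric conjugate addition of an arylboronic acid to a chromone (transmetalation, enantio-determining insertion of C2=C3 into the aryl–palladium bond, protonolysis of the palladium enolate); the pyridine–oxazoline ligand fixes the face of attack and so sets C2 of unit 2 as S independently of the remote unit 1, and the base-free medium spares the unit 1 flavanone.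

Step 13
Reactants: 24 (2S)-8-[(2R,3S)-5,7-bis(benzyloxy)-2-(4-benzyloxyphenyl)-4-oxochroman-3-yl]-5-ethoxy-2-(4-methoxyphenyl)-7-(triisopropylsilyloxy)chroman-4-one
Product: 25 (2S)-8-[(2R,3S)-5,7-bis(benzyloxy)-2-(4-benzyloxyphenyl)-4-oxochroman-3-yl]-5-ethoxy-7-hydroxy-2-(4-methoxyphenyl)chroman-4-one
Conditions: Bu4NF, AcOH (1:1), THF, 0 °C
Reagents that add atoms: none
Why: Fluoride cleaves the aryl silyl ether; acetic acid buffers the phenoxide so that neither flavanone is exposed to base strong enough to open it.

Step 14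
Reactants: 25 (2S)-8-[(2R,3S)-5,7-bis(benzyloxy)-2-(4-benzyloxyphenyl)-4-oxochroman-3-yl]-5-ethoxy-7-hydroxy-2-(4-methoxyphenyl)chroman-4-one
Product: 26 (2S)-8-[(2R,3S)-5,7-dihydroxy-2-(4-hydroxyphenyl)-4-oxochroman-3-yl]-5,7-dihydroxy-2-(4-methoxyphenyl)chroman-4-one
Conditions: BCl3 (excess), C6HMe5 (10 equiv), CH2Cl2, −78 → 0 °C; MeOH quench
Reagents that add atoms: none
Why: Lewis-acid dealkylation; BCl3 removes the three benzyl groups (the benzyl cation is caught by pentamethylbenzene, not by the phloroglucinol rings) and, through its chelate with the C4 carbonyl, the peri ethyl ether at C5 of unit 2, while the unchelated methyl ether is inert at this temperature and the low temperature avoids opening of the flavanones.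

## Compound list

1 | 2,4,6-trihydroxybenzaldehyde | O=Cc1c(O)cc(O)cc1O | starting material
2 | 2,4-bis(benzyloxy)-6-hydroxybenzaldehyde | O=Cc1c(O)cc(OCc2ccccc2)cc1OCc1ccccc1 | intermediate
3 | 4-(benzyloxy)benzaldehyde | O=Cc1ccc(OCc2ccccc2)cc1 | starting material
4 | (E)-3-[4-(benzyloxy)phenyl]prop-2-enal | O=C/C=C/c1ccc(OCc2ccccc2)cc1 | intermediate
5 | (2S)-5,7-bis(benzyloxy)-2-[4-(benzyloxy)phenyl]-2H-chromene-3-carbaldehyde | O=CC1=Cc2c(OCc3ccccc3)cc(OCc3ccccc3)cc2O[C@H]1c1ccc(OCc2ccccc2)cc1 | intermediate
6 | (2S)-5,7-bis(benzyloxy)-2-[4-(benzyloxy)phenyl]-3-ethynyl-2H-chromene | C#CC1=Cc2c(OCc3ccccc3)cc(OCc3ccccc3)cc2O[C@H]1c1ccc(OCc2ccccc2)cc1 | intermediate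
7 | lithium acetylide of 6 | [Li]C#CC1=Cc2c(OCc3ccccc3)cc(OCc3ccccc3)cc2O[C@H]1c1ccc(OCc2ccccc2)cc1 | intermediate
8 | lithium ynolate derived from 7 | [Li]OC#CC1=Cc2c(OCc3ccccc3)cc(OCc3ccccc3)cc2O[C@H]1c1ccc(OCc2ccccc2)cc1 | intermediate
9 | (2S)-5,7-bis(benzyloxy)-2-[4-(benzyloxy)phenyl]-3-[(triisopropylsilyloxy)ethynyl]-2H-chromene | CC(C)[Si](OC#CC1=Cc2c(OCc3ccccc3)cc(OCc3ccccc3)cc2O[C@H]1c1ccc(OCc2ccccc2)cc1)(C(C)C)C(C)C | intermediate
10 | 3-ethoxycyclobut-2-en-1-one | CCOC1=CC(=O)C1 | starting material
11 | 3-ethoxybuta-1,3-dien-1-one (ethoxyvinylketene) | C=C(OCC)C=C=O | intermediate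
12 | 2-[(2S)-chromen-3-yl]-4-(1-ethoxyethenyl)-3-(triisopropylsilyloxy)cyclobut-2-en-1-one, chromenyl as in 9, C4 of the four-membered ring undefined | C=C(OCC)C1C(=O)C(C2=Cc3c(OCc4ccccc4)cc(OCc4ccccc4)cc3O[C@H]2c2ccc(OCc3ccccc3)cc2)=C1O[Si](C(C)C)(C(C)C)C(C)C | intermediate
13 | (3E)-2-[(2S)-chromen-3-yl]-5-ethoxy-3-(triisopropylsilyloxy)hexa-1,3,5-trien-1-one, chromenyl as in 9 | C=C(OCC)/C=C(O[Si](C(C)C)(C(C)C)C(C)C)\C(=C=O)C1=Cc2c(OCc3ccccc3)cc(OCc3ccccc3)cc2O[C@H]1c1ccc(OCc2ccccc2)cc1 | intermediate
14 | 2-[(2S)-chromen-3-yl]-5-ethoxy-3-(triisopropylsilyloxy)cyclohexa-2,4-dien-1-one, chromenyl as in 9 | CCOC1=CC(O[Si](C(C)C)(C(C)C)C(C)C)=C(C2=Cc3c(OCc4ccccc4)cc(OCc4ccccc4)cc3O[C@H]2c2ccc(OCc3ccccc3)cc2)C(=O)C1 | intermediate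
15 | 2-[(2S)-5,7-bis(benzyloxy)-2-(4-benzyloxyphenyl)-2H-chromen-3-yl]-5-ethoxy-3-(triisopropylsilyloxy)phenol | CCOc1cc(O)c(C2=Cc3c(OCc4ccccc4)cc(OCc4ccccc4)cc3O[C@H]2c2ccc(OCc3ccccc3)cc2)c(O[Si](C(C)C)(C(C)C)C(C)C)c1 | intermediate
16 | acetate of 15 | CCOc1cc(OC(C)=O)c(C2=Cc3c(OCc4ccccc4)cc(OCc4ccccc4)cc3O[C@H]2c2ccc(OCc3ccccc3)cc2)c(O[Si](C(C)C)(C(C)C)C(C)C)c1 | intermediate
17 | [(2R,3R,4S)-3-(2-acetoxy-4-ethoxy-6-triisopropylsilyloxyphenyl)-5,7-bis(benzyloxy)-2-(4-benzyloxyphenyl)chroman-4-yl]borane (2,3-cis, 3,4-trans) | CCOc1cc(OC(C)=O)c([C@H]2[C@H](B)c3c(OCc4ccccc4)cc(OCc4ccccc4)cc3O[C@H]2c2ccc(OCc3ccccc3)cc2)c(O[Si](C(C)C)(C(C)C)C(C)C)c1 | intermediate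
18 | 2-[(2R,3R)-5,7-bis(benzyloxy)-2-(4-benzyloxyphenyl)-4-oxochroman-3-yl]-5-ethoxy-3-(triisopropylsilyloxy)phenyl acetate (2,3-cis) | CCOc1cc(OC(C)=O)c([C@H]2C(=O)c3c(OCc4ccccc4)cc(OCc4ccccc4)cc3O[C@H]2c2ccc(OCc3ccccc3)cc2)c(O[Si](C(C)C)(C(C)C)C(C)C)c1 | intermediate
19 | 2-[(2R,3S)-5,7-bis(benzyloxy)-2-(4-benzyloxyphenyl)-4-oxochroman-3-yl]-5-ethoxy-3-(triisopropylsilyloxy)phenyl acetate (2,3-trans) | CCOc1cc(OC(C)=O)c([C@@H]2C(=O)c3c(OCc4ccccc4)cc(OCc4ccccc4)cc3O[C@H]2c2ccc(OCc3ccccc3)cc2)c(O[Si](C(C)C)(C(C)C)C(C)C)c1 | intermediate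
20 | (2R,3S)-3-[3-acetyl-4-ethoxy-2-hydroxy-6-(triisopropylsilyloxy)phenyl]-5,7-bis(benzyloxy)-2-(4-benzyloxyphenyl)chroman-4-one | CCOc1cc(O[Si](C(C)C)(C(C)C)C(C)C)c([C@@H]2C(=O)c3c(OCc4ccccc4)cc(OCc4ccccc4)cc3O[C@H]2c2ccc(OCc3ccccc3)cc2)c(O)c1C(C)=O | intermediate
21 | (E)-3-(dimethylamino)prop-2-enoyl analogue of 20 (enaminone) | CCOc1cc(O[Si](C(C)C)(C(C)C)C(C)C)c([C@@H]2C(=O)c3c(OCc4ccccc4)cc(OCc4ccccc4)cc3O[C@H]2c2ccc(OCc3ccccc3)cc2)c(O)c1C(=O)/C=C/N(C)C | intermediate
22 | 8-[(2R,3S)-5,7-bis(benzyloxy)-2-(4-benzyloxyphenyl)-4-oxochroman-3-yl]-5-ethoxy-7-(triisopropylsilyloxy)-4H-chromen-4-one | CCOc1cc(O[Si](C(C)C)(C(C)C)C(C)C)c([C@@H]2C(=O)c3c(OCc4ccccc4)cc(OCc4ccccc4)cc3O[C@H]2c2ccc(OCc3ccccc3)cc2)c2occc(=O)c12 | intermediate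
23 | (4-methoxyphenyl)boronic acid | COc1ccc(B(O)O)cc1 | starting material
24 | (2S)-8-[(2R,3S)-5,7-bis(benzyloxy)-2-(4-benzyloxyphenyl)-4-oxochroman-3-yl]-5-ethoxy-2-(4-methoxyphenyl)-7-(triisopropylsilyloxy)chroman-4-one | COc1ccc([C@@H]2CC(=O)c3c(OCC)cc(O[Si](C(C)C)(C(C)C)C(C)C)c([C@@H]4C(=O)c5c(OCc6ccccc6)cc(OCc6ccccc6)cc5O[C@H]4c4ccc(OCc5ccccc5)cc4)c3O2)cc1 | intermediate
25 | (2S)-8-[(2R,3S)-5,7-bis(benzyloxy)-2-(4-benzyloxyphenyl)-4-oxochroman-3-yl]-5-ethoxy-7-hydroxy-2-(4-methoxyphenyl)chroman-4-one | COc1ccc([C@@H]2CC(=O)c3c(OCC)cc(O)c([C@@H]4C(=O)c5c(OCc6ccccc6)cc(OCc6ccccc6)cc5O[C@H]4c4ccc(OCc5ccccc5)cc4)c3O2)cc1 | intermediate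
26 | (2S)-8-[(2R,3S)-5,7-dihydroxy-2-(4-hydroxyphenyl)-4-oxochroman-3-yl]-5,7-dihydroxy-2-(4-methoxyphenyl)chroman-4-one | COc1ccc([C@@H]2CC(=O)c3c(O)cc(O)c([C@@H]4C(=O)c5c(O)cc(O)cc5O[C@H]4c4ccc(O)cc4)c3O2)cc1 | target

## Step count and least certain steps

Total: 14 steps. Longest linear sequence: 13 steps (steps 1 and 3–14 from 1); step 2 is a one-step branch.

**Step 6 (key step).** Three things may go wrong.
- Opening of the donor-stabilised cyclobutenone 10 may need a temperature at which the 2H-chromene undergoes reversible oxa-6π ring opening, so that the configuration at C2 erodes.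
- If ketene formation is slow, the siloxyalkyne may rearrange to a silylketene by a 1,3-silyl shift.
- Excess ketene may acylate the product phenol.

Fallback (sets out from 5, returns at 15): the C3–aryl bond is made by cross-coupling instead of annulation. Pinnick oxidation of 5 (NaClO2, NaH2PO4, 2-methylbut-2-ene) would give the chromene-3-carboxylic acid F1. Hunsdiecker-type bromodecarboxylation (N-bromosuccinimide, LiOAc cat., MeCN/H2O) would give the 3-bromo-2H-chromene F2. Suzuki–Miyaura coupling with [4-ethoxy-2,6-bis(allyloxy)phenyl]boronic acid F3 (Pd(OAc)2, SPhos, K3PO4, toluene/H2O, 60 °C) would give the bis(allyl ether) F4. Pd(PPh3)4 with morpholine would remove both allyl groups to the resorcinol F5. One equivalent of triisopropylsilyl chloride with imidazole would silylate one of its two equivalent hydroxyls and give 15. This is longer and brings back the hindered coupling that the annulation avoids.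

**Step 8.** Both faces of the C3=C4 bond are flanked by the ortho substituents of the perpendicular aryl group, so hydroboration may be slow. Slow addition would allow borane to begin reducing the aryl acetate. Oxidation of the hindered benzylic borane by the N-oxide may also be incomplete.

Fallback (sets out from 15, returns at 18): the phenol is left free so that its aryloxyborane delivers B–H intramolecularly to C4. BH3·THF followed by NaOH/H2O2 would give the 2,3-cis chroman-4-ol F6, which is kept away from acid. Selective acetylation of the phenol (Ac2O, K2CO3, acetone, 0 °C) would give the hydroxy acetate F7. Dess–Martin periodinane (NaHCO3, CH2Cl2) would then give 18.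

**Step 10.** The Lewis acid may deacetylate without C-acylation, may send the acyl group to the position para to the ester oxygen, or may attack the silyl ether or the peri benzyl ether.

Fallback (sets out from 19, returns at 20): the acetate is cleaved with NH4OAc in aqueous methanol to the phenol F8. Hoesch acylation (MeCN, ZnCl2, HCl gas, Et2O, 0 °C) would then give the ketiminium chloride F9, which water hydrolyses to 20.

**Step 12.** Insertion into the electron-rich 5,7-dioxygenated chromone may be slow, so that protodeboronation and homocoupling of the electron-rich boronic acid win. Facial selectivity may also be lower than on simple chromones.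

Fallback (sets out from 22, returns at 24): conjugate addition of (4-MeOC6H4)2CuLi (from the aryllithium and CuBr·SMe2) with Me3SiCl in THF at −78 °C would give the silyl enol ether F10 as both C2 epimers. The hindered unit 1 ketone should not react. Dilute acid on work-up would give 24 together with its epimer at C2 of unit 2, F11. Because unit 1 is a single enantiomer, the two are diastereomers and are separated by chromatography.

**Step 3.** The aldol step onto the hindered, electron-rich formyl group of 2 may be slow. The reversible oxa-Michael step would then equilibrate and the enantiomeric purity would fall.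

Fallback (sets out from 2 and 4, returns at 5): the racemic domino reaction with pyrrolidine and benzoic acid would give the racemic chromene aldehyde F12. It is resolved by preparative chromatography on a chiral stationary phase to give 5.

## Further compounds

F1 | step 6 | (2S)-5,7-bis(benzyloxy)-2-[4-(benzyloxy)phenyl]-2H-chromene-3-carboxylic acid | OC(=O)C1=Cc2c(OCc3ccccc3)cc(OCc3ccccc3)cc2O[C@H]1c1ccc(OCc2ccccc2)cc1
F2 | step 6 | (2S)-5,7-bis(benzyloxy)-2-[4-(benzyloxy)phenyl]-3-bromo-2H-chromene | BrC1=Cc2c(OCc3ccccc3)cc(OCc3ccccc3)cc2O[C@H]1c1ccc(OCc2ccccc2)cc1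
F3 | step 6 | [4-ethoxy-2,6-bis(prop-2-en-1-yloxy)phenyl]boronic acid | CCOc1cc(OCC=C)c(B(O)O)c(OCC=C)c1
F4 | step 6 | (2S)-3-[4-ethoxy-2,6-bis(prop-2-en-1-yloxy)phenyl]-5,7-bis(benzyloxy)-2-[4-(benzyloxy)phenyl]-2H-chromene | CCOc1cc(OCC=C)c(C2=Cc3c(OCc4ccccc4)cc(OCc4ccccc4)cc3O[C@H]2c2ccc(OCc3ccccc3)cc2)c(OCC=C)c1
F5 | step 6 | 2-[(2S)-5,7-bis(benzyloxy)-2-(4-benzyloxyphenyl)-2H-chromen-3-yl]-5-ethoxybenzene-1,3-diol | CCOc1cc(O)c(C2=Cc3c(OCc4ccccc4)cc(OCc4ccccc4)cc3O[C@H]2c2ccc(OCc3ccccc3)cc2)c(O)c1
F6 | step 8 | 2-[(2R,3S,4S)-5,7-bis(benzyloxy)-2-(4-benzyloxyphenyl)-4-hydroxychroman-3-yl]-5-ethoxy-3-(triisopropylsilyloxy)phenol (2,3-cis, 3,4-trans) | CCOc1cc(O)c([C@H]2[C@H](O)c3c(OCc4ccccc4)cc(OCc4ccccc4)cc3O[C@H]2c2ccc(OCc3ccccc3)cc2)c(O[Si](C(C)C)(C(C)C)C(C)C)c1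
F7 | step 8 | 2-[(2R,3S,4S)-5,7-bis(benzyloxy)-2-(4-benzyloxyphenyl)-4-hydroxychroman-3-yl]-5-ethoxy-3-(triisopropylsilyloxy)phenyl acetate | CCOc1cc(OC(C)=O)c([C@H]2[C@H](O)c3c(OCc4ccccc4)cc(OCc4ccccc4)cc3O[C@H]2c2ccc(OCc3ccccc3)cc2)c(O[Si](C(C)C)(C(C)C)C(C)C)c1
F8 | step 10 | (2R,3S)-5,7-bis(benzyloxy)-2-(4-benzyloxyphenyl)-3-[4-ethoxy-2-hydroxy-6-(triisopropylsilyloxy)phenyl]chroman-4-one | CCOc1cc(O)c([C@@H]2C(=O)c3c(OCc4ccccc4)cc(OCc4ccccc4)cc3O[C@H]2c2ccc(OCc3ccccc3)cc2)c(O[Si](C(C)C)(C(C)C)C(C)C)c1
F9 | step 10 | ketiminium chloride of 20 (C=NH2+ in place of the acetyl C=O) | CCOc1cc(O[Si](C(C)C)(C(C)C)C(C)C)c([C@@H]2C(=O)c3c(OCc4ccccc4)cc(OCc4ccccc4)cc3O[C@H]2c2ccc(OCc3ccccc3)cc2)c(O)c1C(C)=[NH2+].[Cl-]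
F10 | step 12 | trimethylsilyl enol ether of 24, both configurations at C2 of unit 2 | COc1ccc(C2C=C(O[Si](C)(C)C)c3c(OCC)cc(O[Si](C(C)C)(C(C)C)C(C)C)c([C@@H]4C(=O)c5c(OCc6ccccc6)cc(OCc6ccccc6)cc5O[C@H]4c4ccc(OCc5ccccc5)cc4)c3O2)cc1
F11 | step 12 | (2R)-epimer of 24 at C2 of unit 2 | COc1ccc([C@H]2CC(=O)c3c(OCC)cc(O[Si](C(C)C)(C(C)C)C(C)C)c([C@@H]4C(=O)c5c(OCc6ccccc6)cc(OCc6ccccc6)cc5O[C@H]4c4ccc(OCc5ccccc5)cc4)c3O2)cc1
F12 | step 3 | racemic 5,7-bis(benzyloxy)-2-[4-(benzyloxy)phenyl]-2H-chromene-3-carbaldehyde | O=CC1=Cc2c(OCc3ccccc3)cc(OCc3ccccc3)cc2OC1c1ccc(OCc2ccccc2)cc1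
A1 | alternative 1 | protected 2'-hydroxy-α-aryl chalcone of unit 1 | O=C(c1c(O)cc(OCc2ccccc2)cc1OCc1ccccc1)/C(=C/c1ccc(OCc2ccccc2)cc1)c1c(OCOC)cc(OCc2ccccc2)cc1OCOC
A2 | alternative 1 | (E)-2-[4-(benzyloxy)-2,6-bis(methoxymethoxy)phenyl]-3-[4-(benzyloxy)phenyl]acrylic acid | OC(=O)/C(=C/c1ccc(OCc2ccccc2)cc1)c1c(OCOC)cc(OCc2ccccc2)cc1OCOC
A3 | alternative 1 | 3,5-bis(benzyloxy)benzyne | C1#CC(OCc2ccccc2)=CC(OCc2ccccc2)=C1
A4 | alternative 2 | protected trans-2,3-diaryl chroman-4-one of unit 1 with two allyl ethers | C=CCOc1cc(OCc2ccccc2)cc(OCC=C)c1[C@@H]1C(=O)c2c(OCc3ccccc3)cc(OCc3ccccc3)cc2O[C@H]1c1ccc(OCc2ccccc2)cc1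
A5 | alternative 2 | 1-[2,4-bis(benzyloxy)-6-hydroxyphenyl]-2-[4-(benzyloxy)-2,6-bis(allyloxy)phenyl]ethanone | O=C(Cc1c(OCC=C)cc(OCc2ccccc2)cc1OCC=C)c1c(O)cc(OCc2ccccc2)cc1OCc1ccccc1
A6 | alternative 3 | (3S)-3-[4-(benzyloxy)-2,6-bis(methoxymethoxy)phenyl]-5,7-bis(benzyloxy)chroman-2-ol | COCOc1cc(OCc2ccccc2)cc(OCOC)c1[C@@H]1Cc2c(OCc3ccccc3)cc(OCc3ccccc3)cc2OC1O
A7 | alternative 3 | 2-[4-(benzyloxy)-2,6-bis(methoxymethoxy)phenyl]acetaldehyde | O=CCc1c(OCOC)cc(OCc2ccccc2)cc1OCOC
A8 | alternative 3 | 3,5-bis(benzyloxy)-2-[(phenylsulfonyl)methyl]phenol | Oc1cc(OCc2ccccc2)cc(OCc2ccccc2)c1CS(=O)(=O)c1ccccc1
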